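**Plan** (atoms carry the numbers of the C15 chain, C1 = alkyne CH to C15 = ethyl CH3; ring A is the oxane made of O and C9–C13)
Cuts: C12–Br and C10–Cl back to oxygen on both carbons; then O–C9 of ring A, which unfolds the ring into a furan (C9–C12) with its carbinol at C13; then C8–C9 (furyllithium plus a C1–C8 chloro-epoxide); then C5–C6 (allylic bromide plus propargyl alcohol).
Enabling feature: ring A has oxygen on C9 and C13, a heteroatom on C10 and on C12, and a bare CH2 at C11, which is exactly what a 2,5-disubstituted furan with a C13 carbinol delivers on oxidative ring expansion.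
Forward: the C1–C8 chain is joined at C5–C6, the furan is attached at C8–C9, ring A (the only ring) closes in the key step, and the halogens and the acetate follow.
Stereochemistry: C13 by Noyori transfer hydrogenation; C7 and C6 by Sharpless epoxidation and invertive chloride opening; C9, C10 and C12 by relay from C13 inside ring A (axial hydride at C9, epoxidation anti to C8, equatorial hydride at C12), with C10 and C12 then inverted by halide.

Key step: step 14

Remark: hemiketal 20 should form as a mixture of anomers; the anomer with axial hydroxyl is written, and both give the same oxocarbenium ion in step 15.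

Step 1
Reactants: 1 (E)-pent-2-en-4-yn-1-ol
Product: 3 (E)-5-(triisopropylsilyl)pent-2-en-4-yn-1-ol, via bis(bromomagnesium) dianion 2 (not isolated)
Conditions: EtMgBr (2.2 equiv), THF, 0 to 45 °C; then i-Pr3SiCl, reflux; aq. NH4Cl
Reagents that add atoms: chlorotriisopropylsilane CC(C)[Si](Cl)(C(C)C)C(C)C; ethylmagnesium bromide CC[Mg]Br (its magnesium and bromine stay in 2 only)
Why: C-silylation of a hydroxy-alkyne dianion, in which the hindered silyl chloride should react at the acetylide carbon and not at the poorly nucleophilic bromomagnesium alkoxide; the i-Pr3Si group is chosen because it withstands K2CO3/MeOH, n-BuLi, HF·pyridine and hydride reagents later.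

Step 2
Reactants: 3 (E)-5-(triisopropylsilyl)pent-2-en-4-yn-1-ol
Product: 4 (E)-(5-bromopent-3-en-1-yn-1-yl)triisopropylsilane
Conditions: CBr4, PPh3, CH2Cl2, 0 °C
Reagents that add atoms: tetrabromomethane BrC(Br)(Br)Br
Why: Appel reaction of a primary allylic alcohol, an SN2 displacement of the alkoxyphosphonium ion that leaves the E alkene untouched.

Step 3
Reactants: 4 allylic bromide; 5 prop-2-yn-1-ol
Product: 6 (E)-8-(triisopropylsilyl)oct-5-ene-2,7-diyn-1-ol
Conditions: CuI, NaI, K2CO3, DMF, rt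
Reagents that add atoms: none
Why: Copper acetylide alkylation of a terminal alkyne with an allylic halide, in which the acetylide from 5 attacks the unhindered primary carbon C5 in the SN2 sense to form C5–C6 as the linear skipped enediyne, the free hydroxyl being tolerated under carbonate.

Step 4
Reactants: 6 enediynol
Product: 7 (2E,5E)-8-(triisopropylsilyl)octa-2,5-dien-7-yn-1-ol
Conditions: NaAlH2(OCH2CH2OMe)2, THF, 0 °C; aq. potassium sodium tartrate
Reagents that add atoms: none
Why: Alkoxide-directed trans-hydroalumination of a propargylic alcohol gives the E allylic alcohol only, while the silyl alkyne, which has no hydroxyl to direct the aluminium hydride, should stay intact.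

Step 5
Reactants: 7 dienynol
Product: 8 {(2S,3S)-3-[(E)-5-(triisopropylsilyl)pent-2-en-4-yn-1-yl]oxiran-2-yl}methanol
Conditions: Ti(OiPr)4 (cat.), L-(+)-diethyl tartrate (cat.), t-BuOOH, 4 Å molecular sieves, CH2Cl2, −20 °C
Reagents that add atoms: tert-butyl hydroperoxide CC(C)(C)OO
Why: Sharpless asymmetric epoxidation, in which the L-(+)-tartrate titanium complex delivers oxygen to the face of the E allylic alcohol that gives the (2S,3S)-epoxy alcohol, setting C7 as S; the enyne alkene lacks the allylic hydroxyl and is not epoxidised.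

Step 6
Reactants: 8 epoxy alcohol
Product: 9 (2S,3R,5E)-3-chloro-8-(triisopropylsilyl)oct-5-en-7-yne-1,2-diol
Conditions: ClTi(OiPr)3, CH2Cl2, 0 °C to rt; aq. tartaric acid
Reagents that add atoms: chlorotitanium triisopropoxide CC(C)O[Ti](Cl)(OC(C)C)OC(C)C
Why: Titanium-assisted C3-selective opening of a 2,3-epoxy alcohol, in which chelation of titanium by both oxygens directs chloride to C6 with inversion, setting the 6R chloride anti to the C7 hydroxyl.

Step 7
Reactants: 9 chloro diol
Product: 10 (2S,3R,5E)-3-chloro-2-hydroxy-8-(triisopropylsilyl)oct-5-en-7-yn-1-yl 4-methylbenzenesulfonate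
Conditions: TsCl, Bu2SnO (cat.), Et3N, CH2Cl2, 0 °C to rt
Reagents that add atoms: 4-methylbenzenesulfonyl chloride Cc1ccc(cc1)S(Cl)(=O)=O
Why: Bu2SnO-catalysed sulfonylation through the stannylene acetal discriminates the primary C8 hydroxyl of the 1,2-diol from the secondary C7 hydroxyl.

Step 8
Reactants: 10 primary tosylate
Product: 11 (2S)-2-[(1R,3E)-1-chloro-6-(triisopropylsilyl)hex-3-en-5-yn-1-yl]oxirane
Conditions: K2CO3, MeOH, 0 °C
Reagents that add atoms: none
Why: Intramolecular Williamson closure (3-exo-tet) of the C7 alkoxide onto the primary sulfonate, which is displaced far faster than the secondary chloride, so that C7 and C6 keep their configurations and the C-silyl alkyne survives the carbonate.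

Step 9
Reactants: 12 1-(furan-2-yl)propan-1-one
Product: 13 (S)-1-(furan-2-yl)propan-1-ol
Conditions: RuCl(p-cymene)[(S,S)-TsDPEN] (cat.), HCO2H/Et3N (5:2), rt
Reagents that add atoms: none
Why: Noyori asymmetric transfer hydrogenation of a heteroaryl alkyl ketone, in which the (S,S)-TsDPEN complex, known to give S carbinols from aryl alkyl ketones through its CH/π-organised six-membered transition state, sets C13 as S.

Step 10
Reactants: 13 (S)-furyl carbinol
Product: 14 (S)-triethyl[1-(furan-2-yl)propoxy]silane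
Conditions: Et3SiCl, imidazole, CH2Cl2, 0 °C to rt
Reagents that add atoms: chlorotriethylsilane CC[Si](Cl)(CC)CC
Why: Standard silylation; the Et3Si ether tolerates n-BuLi at low temperature and can later be removed beside a t-BuMe2Si ether.

Step 11
Reactants: 14 silyl ether of the furyl carbinol; 11 chloro-epoxide
Product: 16 (2S,3R,5E)-3-chloro-1-{5-[(S)-1-(triethylsilyloxy)propyl]furan-2-yl}-8-(triisopropylsilyl)oct-5-en-7-yn-2-ol, via 5-lithiofuran 15 (not isolated)
Conditions: n-BuLi, THF, −78 to 0 °C; then −78 °C, 11, BF3·OEt2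
Reagents that add atoms: n-butyllithium [Li]CCCC (its lithium stays in 15 only)
Why: α-Lithiation of the 2-substituted furan at its free C5 position followed by BF3-promoted SN2 opening of the terminal epoxide at the unsubstituted C8 forms the C8–C9 bond; C7 and C6 are not reacting centres, and the low temperature should outrun proton transfer or elimination in the chloro-epoxide.

Step 12
Reactants: 16 secondary alcohol
Product: 17 tert-butyl{[(2S,3R,5E)-3-chloro-1-{5-[(S)-1-(triethylsilyloxy)propyl]furan-2-yl}-8-(triisopropylsilyl)oct-5-en-7-yn-2-yl]oxy}dimethylsilane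
Conditions: t-BuMe2SiOTf, 2,6-lutidine, CH2Cl2, −78 °C
Reagents that add atoms: tert-butyldimethylsilyl trifluoromethanesulfonate CC(C)(C)[Si](C)(C)OS(=O)(=O)C(F)(F)F
Why: Silylation of a hindered secondary alcohol with a silyl triflate; the C7 oxygen must be capped so that it cannot add to C10 of the enone formed in step 14.

Step 13
Reactants: 17 bis-silyl ether
Product: 18 (S)-1-{5-[(2S,3R,5E)-2-(tert-butyldimethylsilyloxy)-3-chloro-8-(triisopropylsilyl)oct-5-en-7-yn-1-yl]furan-2-yl}propan-1-ol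
Conditions: HF·pyridine, pyridine, THF, 0 °C
Reagents that add atoms: none
Why: Selective cleavage of the less hindered Et3Si ether beside the t-BuMe2Si ether and the C-silyl alkyne by pyridine-buffered HF, a medium too weakly acidic to ionise the furfuryl C–O bond, so that C13 is expected to stay S.

Step 14
Reactants: 18 furyl carbinol
Product: 20 (2S,6R)-6-[(2S,3R,5E)-2-(tert-butyldimethylsilyloxy)-3-chloro-8-(triisopropylsilyl)oct-5-en-7-yn-1-yl]-2-ethyl-6-hydroxy-2H-pyran-3(6H)-one, via Z-enedione 19 (not isolated)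
Conditions: VO(acac)2 (cat.), t-BuOOH, CH2Cl2, 0 °C to rt
Reagents that add atoms: tert-butyl hydroperoxide CC(C)(C)OO
Why: The C13 hydroxyl binds the vanadium peroxide, which delivers oxygen to the adjacent C12=C11 bond of the furan, and the resulting 2,5-dioxygenated dihydrofuran opens to the Z-enedione 19 with ketones at C12 and C9 and the alkene at C10=C11. The C13 hydroxyl then adds to the C9 carbonyl, forming O–C9 and closing ring A by 6-exo-trig hemiketalisation; this is the Achmatowicz rearrangement of a 2,5-disubstituted furyl carbinol, the closest known reaction type. The only new stereocenter is the hemiketal carbon C9, set under thermodynamic control by the anomeric effect (hydroxyl axial, side chain equatorial and cis to ethyl), and it is erased in step 15. C13 is not a reacting centre and should keep its S configuration. The step needs oxidation of the furan and not of the enyne, which the hydroxyl-directed oxidant and the far higher electron density of the furan secure. The product holds the C12 ketone and the C10=C11 enone, so oxygen can later be placed at C10 and C12 with C11 left untouched.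

Step 15
Reactants: 20 hemiketal
Product: 21 (2S,6R)-6-[(2S,3R,5E)-2-(tert-butyldimethylsilyloxy)-3-chloro-8-(triisopropylsilyl)oct-5-en-7-yn-1-yl]-2-ethyl-2H-pyran-3(6H)-one
Conditions: Et3SiH, CF3CO2H, CH2Cl2, −40 °C
Reagents that add atoms: none
Why: Kishi-type ionic reduction of the hemiketal, in which CF3CO2H ionises C9 to the conjugated oxocarbenium ion and Et3SiH adds along the axial trajectory of the half-chair that keeps the C13 ethyl group pseudo-equatorial, so that C9 becomes R with the side chain cis to ethyl; the silyl ether and the C-silyl alkyne should survive the short cold exposure.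

Step 16
Reactants: 21 cis-dihydropyranone
Product: 22 (1R,2R,4S,6R)-2-[(2S,3R,5E)-2-(tert-butyldimethylsilyloxy)-3-chloro-8-(triisopropylsilyl)oct-5-en-7-yn-1-yl]-4-ethyl-3,7-dioxabicyclo[4.1.0]heptan-5-one
Conditions: t-BuOOH, DBU, CH2Cl2, 0 °C
Reagents that add atoms: tert-butyl hydroperoxide CC(C)(C)OO
Why: Weitz–Scheffer nucleophilic epoxidation of the enone, in which t-BuOO− adds to C10 on the face opposite to the neighbouring C8 substituent and the enolate closes onto oxygen, so that the epoxide oxygen ends trans to the side chain and to ethyl; the enyne alkene is no Michael acceptor and is inert, and C13 sits in its favoured equatorial orientation.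

Step 17
Reactants: 22 epoxy ketone
Product: 23 (2S,5S,6R)-6-[(2S,3R,5E)-2-(tert-butyldimethylsilyloxy)-3-chloro-8-(triisopropylsilyl)oct-5-en-7-yn-1-yl]-2-ethyl-5-hydroxydihydro-2H-pyran-3(4H)-one
Conditions: (PhSe)2, NaBH4, EtOH, then AcOH, 0 °C; 22 in THF
Reagents that add atoms: none
Why: Miyashita reduction of an α,β-epoxy ketone, in which benzeneselenolate opens the epoxide at C11 next to the carbonyl and a second selenolate removes selenium to give an enolate that AcOH protonates, so the C10–O bond keeps its configuration (equatorial 10S alcohol, trans to C8) and the buffered medium avoids β-elimination.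

Step 18
Reactants: 23 β-hydroxy ketone
Product: 24 (2S,5S,6R)-6-[(2S,3R,5E)-2-(tert-butyldimethylsilyloxy)-3-chloro-8-(triisopropylsilyl)oct-5-en-7-yn-1-yl]-2-ethyl-5-(triethylsilyloxy)dihydro-2H-pyran-3(4H)-one
Conditions: Et3SiCl, imidazole, CH2Cl2, 0 °C
Reagents that add atoms: chlorotriethylsilane CC[Si](Cl)(CC)CC
Why: Mild silylation keeps the C10 oxygen apart from the C12 oxygen for the two different halogenations and avoids β-elimination of the hydroxy ketone.

Step 19
Reactants: 24 silyloxy ketone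
Product: 25 (2S,3S,5S,6R)-6-[(2S,3R,5E)-2-(tert-butyldimethylsilyloxy)-3-chloro-8-(triisopropylsilyl)oct-5-en-7-yn-1-yl]-2-ethyl-5-(triethylsilyloxy)tetrahydro-2H-pyran-3-ol
Conditions: LiBH(s-Bu)3, THF, −78 °C
Reagents that add atoms: none
Why: Reduction of the ring ketone by a bulky trialkylborohydride, which attacks along the equatorial trajectory and so gives the axial 12S alcohol cis to the equatorial C13 ethyl group.

Step 20
Reactants: 25 axial C12 alcohol
Product: 26 (2R,3S,5R,6S)-5-bromo-2-[(2S,3R,5E)-2-(tert-butyldimethylsilyloxy)-3-chloro-8-(triisopropylsilyl)oct-5-en-7-yn-1-yl]-6-ethyl-3-(triethylsilyloxy)tetrahydro-2H-pyran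
Conditions: CBr4, P(n-C8H17)3, toluene, 70 °C
Reagents that add atoms: tetrabromomethane BrC(Br)(Br)Br
Why: Appel-type bromination, in which the axial alkoxyphosphonium ion at C12 is displaced by bromide from the equatorial side with inversion, setting the equatorial 12R bromide; the silyl ethers are inert to the neutral reagent.

Step 21
Reactants: 26 bromide
Product: 27 (2R,3S,5R,6S)-5-bromo-2-[(2S,3R,5E)-2-(tert-butyldimethylsilyloxy)-3-chloro-8-(triisopropylsilyl)oct-5-en-7-yn-1-yl]-6-ethyltetrahydro-2H-pyran-3-ol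
Conditions: pyridinium p-toluenesulfonate (cat.), MeOH/CH2Cl2, 0 °C to rt
Reagents that add atoms: none
Why: Acid-catalysed methanolysis removes the Et3Si ether while the bulkier t-BuMe2Si ether at C7 and the C-silyl alkyne are expected to persist.

Step 22
Reactants: 27 equatorial C10 alcohol
Product: 28 (2R,3R,5R,6S)-5-bromo-2-[(2S,3R,5E)-2-(tert-butyldimethylsilyloxy)-3-chloro-8-(triisopropylsilyl)oct-5-en-7-yn-1-yl]-3-chloro-6-ethyltetrahydro-2H-pyran
Conditions: CCl4, P(n-C8H17)3, toluene, 80 °C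
Reagents that add atoms: tetrachloromethane ClC(Cl)(Cl)Cl
Why: Appel-type chlorination, in which the equatorial alkoxyphosphonium ion at C10 is displaced by chloride along the axial trajectory with inversion, setting the axial 10R chloride cis to the C9 side chain.

Step 23
Reactants: 28 ring dihalide
Product: 29 (2S,3R,5E)-1-[(2R,3R,5R,6S)-5-bromo-3-chloro-6-ethyltetrahydro-2H-pyran-2-yl]-3-chloro-8-(triisopropylsilyl)oct-5-en-7-yn-2-ol
Conditions: HF·pyridine, THF, 0 °C to rt
Reagents that add atoms: none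
Why: Acidic fluoride cleaves the t-BuMe2Si ether without generating an alkoxide, so the C6/C7 chlorohydrin cannot close to an epoxide, and the alkynyl C–Si bond is stable to HF.

Step 24
Reactants: 29 C7 alcohol
Product: 30 (2S,3R,5E)-1-[(2R,3R,5R,6S)-5-bromo-3-chloro-6-ethyltetrahydro-2H-pyran-2-yl]-3-chloro-8-(triisopropylsilyl)oct-5-en-7-yn-2-yl acetate
Conditions: Ac2O, pyridine, DMAP (cat.), CH2Cl2, 0 °C to rt
Reagents that add atoms: acetic anhydride CC(=O)OC(C)=O
Why: DMAP-catalysed acylation of the secondary alcohol with retention at C7.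

Step 25
Reactants: 30 silyl alkyne acetate
Product: 31 (2S,3R,5E)-1-[(2R,3R,5R,6S)-5-bromo-3-chloro-6-ethyltetrahydro-2H-pyran-2-yl]-3-chlorooct-5-en-7-yn-2-yl acetate
Conditions: n-Bu4NF, AcOH, THF, 0 °C
Reagents that add atoms: none
Why: Fluoride-induced protodesilylation of the alkynylsilane frees the terminal enyne, and AcOH buffering is meant to protect the acetate and the secondary halides from basic fluoride.

**Compound list**
1 | (E)-pent-2-en-4-yn-1-ol | OC/C=C/C#C | starting material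
2 | bromomagnesium (E)-5-(bromomagnesio)pent-2-en-4-yn-1-olate | Br[Mg]OC/C=C/C#C[Mg]Br | intermediate
3 | (E)-5-(triisopropylsilyl)pent-2-en-4-yn-1-ol | OC/C=C/C#C[Si](C(C)C)(C(C)C)C(C)C | intermediate
4 | (E)-(5-bromopent-3-en-1-yn-1-yl)triisopropylsilane | BrC/C=C/C#C[Si](C(C)C)(C(C)C)C(C)C | intermediate
5 | prop-2-yn-1-ol (propargyl alcohol) | C#CCO | starting material
6 | (E)-8-(triisopropylsilyl)oct-5-ene-2,7-diyn-1-ol | OCC#CC/C=C/C#C[Si](C(C)C)(C(C)C)C(C)C | intermediate
7 | (2E,5E)-8-(triisopropylsilyl)octa-2,5-dien-7-yn-1-ol | OC/C=C/C/C=C/C#C[Si](C(C)C)(C(C)C)C(C)C | intermediate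
8 | {(2S,3S)-3-[(E)-5-(triisopropylsilyl)pent-2-en-4-yn-1-yl]oxiran-2-yl}methanol | OC[C@@H]1O[C@H]1C/C=C/C#C[Si](C(C)C)(C(C)C)C(C)C | intermediate
9 | (2S,3R,5E)-3-chloro-8-(triisopropylsilyl)oct-5-en-7-yne-1,2-diol | OC[C@H](O)[C@H](Cl)C/C=C/C#C[Si](C(C)C)(C(C)C)C(C)C | intermediate
10 | (2S,3R,5E)-3-chloro-2-hydroxy-8-(triisopropylsilyl)oct-5-en-7-yn-1-yl 4-methylbenzenesulfonate | Cc1ccc(cc1)S(=O)(=O)OC[C@H](O)[C@H](Cl)C/C=C/C#C[Si](C(C)C)(C(C)C)C(C)C | intermediate
11 | (2S)-2-[(1R,3E)-1-chloro-6-(triisopropylsilyl)hex-3-en-5-yn-1-yl]oxirane | C1O[C@@H]1[C@H](Cl)C/C=C/C#C[Si](C(C)C)(C(C)C)C(C)C | intermediate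
12 | 1-(furan-2-yl)propan-1-one | CCC(=O)c1ccco1 | starting material
13 | (S)-1-(furan-2-yl)propan-1-ol | CC[C@H](O)c1ccco1 | intermediate
14 | (S)-triethyl[1-(furan-2-yl)propoxy]silane | CC[C@H](O[Si](CC)(CC)CC)c1ccco1 | intermediate
15 | {5-[(S)-1-(triethylsilyloxy)propyl]furan-2-yl}lithium | CC[C@H](O[Si](CC)(CC)CC)c1ccc([Li])o1 | intermediate
16 | (2S,3R,5E)-3-chloro-1-{5-[(S)-1-(triethylsilyloxy)propyl]furan-2-yl}-8-(triisopropylsilyl)oct-5-en-7-yn-2-ol | CC[C@H](O[Si](CC)(CC)CC)c1ccc(C[C@H](O)[C@H](Cl)C/C=C/C#C[Si](C(C)C)(C(C)C)C(C)C)o1 | intermediate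
17 | tert-butyl{[(2S,3R,5E)-3-chloro-1-{5-[(S)-1-(triethylsilyloxy)propyl]furan-2-yl}-8-(triisopropylsilyl)oct-5-en-7-yn-2-yl]oxy}dimethylsilane | CC[C@H](O[Si](CC)(CC)CC)c1ccc(C[C@H](O[Si](C)(C)C(C)(C)C)[C@H](Cl)C/C=C/C#C[Si](C(C)C)(C(C)C)C(C)C)o1 | intermediate
18 | (S)-1-{5-[(2S,3R,5E)-2-(tert-butyldimethylsilyloxy)-3-chloro-8-(triisopropylsilyl)oct-5-en-7-yn-1-yl]furan-2-yl}propan-1-ol | CC[C@H](O)c1ccc(C[C@H](O[Si](C)(C)C(C)(C)C)[C@H](Cl)C/C=C/C#C[Si](C(C)C)(C(C)C)C(C)C)o1 | intermediate
19 | (3S,5Z,9S,10R,12E)-9-(tert-butyldimethylsilyloxy)-10-chloro-3-hydroxy-15-(triisopropylsilyl)pentadeca-5,12-dien-14-yne-4,7-dione | CC[C@H](O)C(=O)/C=C\C(=O)C[C@H](O[Si](C)(C)C(C)(C)C)[C@H](Cl)C/C=C/C#C[Si](C(C)C)(C(C)C)C(C)C | intermediate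
20 | (2S,6R)-6-[(2S,3R,5E)-2-(tert-butyldimethylsilyloxy)-3-chloro-8-(triisopropylsilyl)oct-5-en-7-yn-1-yl]-2-ethyl-6-hydroxy-2H-pyran-3(6H)-one | CC[C@@H]1O[C@](O)(C[C@H](O[Si](C)(C)C(C)(C)C)[C@H](Cl)C/C=C/C#C[Si](C(C)C)(C(C)C)C(C)C)C=CC1=O | intermediate
21 | (2S,6R)-6-[(2S,3R,5E)-2-(tert-butyldimethylsilyloxy)-3-chloro-8-(triisopropylsilyl)oct-5-en-7-yn-1-yl]-2-ethyl-2H-pyran-3(6H)-one (2,6-cis) | CC[C@@H]1O[C@H](C[C@H](O[Si](C)(C)C(C)(C)C)[C@H](Cl)C/C=C/C#C[Si](C(C)C)(C(C)C)C(C)C)C=CC1=O | intermediate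
22 | (1R,2R,4S,6R)-2-[(2S,3R,5E)-2-(tert-butyldimethylsilyloxy)-3-chloro-8-(triisopropylsilyl)oct-5-en-7-yn-1-yl]-4-ethyl-3,7-dioxabicyclo[4.1.0]heptan-5-one (epoxide oxygen trans to the side chain and to ethyl) | CC[C@@H]1O[C@H](C[C@H](O[Si](C)(C)C(C)(C)C)[C@H](Cl)C/C=C/C#C[Si](C(C)C)(C(C)C)C(C)C)[C@H]2O[C@H]2C1=O | intermediate
23 | (2S,5S,6R)-6-[(2S,3R,5E)-2-(tert-butyldimethylsilyloxy)-3-chloro-8-(triisopropylsilyl)oct-5-en-7-yn-1-yl]-2-ethyl-5-hydroxydihydro-2H-pyran-3(4H)-one | CC[C@@H]1O[C@H](C[C@H](O[Si](C)(C)C(C)(C)C)[C@H](Cl)C/C=C/C#C[Si](C(C)C)(C(C)C)C(C)C)[C@@H](O)CC1=O | intermediate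
24 | (2S,5S,6R)-6-[(2S,3R,5E)-2-(tert-butyldimethylsilyloxy)-3-chloro-8-(triisopropylsilyl)oct-5-en-7-yn-1-yl]-2-ethyl-5-(triethylsilyloxy)dihydro-2H-pyran-3(4H)-one | CC[C@@H]1O[C@H](C[C@H](O[Si](C)(C)C(C)(C)C)[C@H](Cl)C/C=C/C#C[Si](C(C)C)(C(C)C)C(C)C)[C@@H](O[Si](CC)(CC)CC)CC1=O | intermediate
25 | (2S,3S,5S,6R)-6-[(2S,3R,5E)-2-(tert-butyldimethylsilyloxy)-3-chloro-8-(triisopropylsilyl)oct-5-en-7-yn-1-yl]-2-ethyl-5-(triethylsilyloxy)tetrahydro-2H-pyran-3-ol | CC[C@@H]1O[C@H](C[C@H](O[Si](C)(C)C(C)(C)C)[C@H](Cl)C/C=C/C#C[Si](C(C)C)(C(C)C)C(C)C)[C@@H](O[Si](CC)(CC)CC)C[C@@H]1O | intermediate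
26 | (2R,3S,5R,6S)-5-bromo-2-[(2S,3R,5E)-2-(tert-butyldimethylsilyloxy)-3-chloro-8-(triisopropylsilyl)oct-5-en-7-yn-1-yl]-6-ethyl-3-(triethylsilyloxy)tetrahydro-2H-pyran | CC[C@@H]1O[C@H](C[C@H](O[Si](C)(C)C(C)(C)C)[C@H](Cl)C/C=C/C#C[Si](C(C)C)(C(C)C)C(C)C)[C@@H](O[Si](CC)(CC)CC)C[C@H]1Br | intermediate
27 | (2R,3S,5R,6S)-5-bromo-2-[(2S,3R,5E)-2-(tert-butyldimethylsilyloxy)-3-chloro-8-(triisopropylsilyl)oct-5-en-7-yn-1-yl]-6-ethyltetrahydro-2H-pyran-3-ol | CC[C@@H]1O[C@H](C[C@H](O[Si](C)(C)C(C)(C)C)[C@H](Cl)C/C=C/C#C[Si](C(C)C)(C(C)C)C(C)C)[C@@H](O)C[C@H]1Br | intermediate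
28 | (2R,3R,5R,6S)-5-bromo-2-[(2S,3R,5E)-2-(tert-butyldimethylsilyloxy)-3-chloro-8-(triisopropylsilyl)oct-5-en-7-yn-1-yl]-3-chloro-6-ethyltetrahydro-2H-pyran | CC[C@@H]1O[C@H](C[C@H](O[Si](C)(C)C(C)(C)C)[C@H](Cl)C/C=C/C#C[Si](C(C)C)(C(C)C)C(C)C)[C@H](Cl)C[C@H]1Br | intermediate
29 | (2S,3R,5E)-1-[(2R,3R,5R,6S)-5-bromo-3-chloro-6-ethyltetrahydro-2H-pyran-2-yl]-3-chloro-8-(triisopropylsilyl)oct-5-en-7-yn-2-ol | CC[C@@H]1O[C@H](C[C@H](O)[C@H](Cl)C/C=C/C#C[Si](C(C)C)(C(C)C)C(C)C)[C@H](Cl)C[C@H]1Br | intermediate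
30 | (2S,3R,5E)-1-[(2R,3R,5R,6S)-5-bromo-3-chloro-6-ethyltetrahydro-2H-pyran-2-yl]-3-chloro-8-(triisopropylsilyl)oct-5-en-7-yn-2-yl acetate | CC[C@@H]1O[C@H](C[C@H](OC(C)=O)[C@H](Cl)C/C=C/C#C[Si](C(C)C)(C(C)C)C(C)C)[C@H](Cl)C[C@H]1Br | intermediate
31 | (2S,3R,5E)-1-[(2R,3R,5R,6S)-5-bromo-3-chloro-6-ethyltetrahydro-2H-pyran-2-yl]-3-chlorooct-5-en-7-yn-2-yl acetate (6R,7S,9R,10R,12R,13S in chain numbering) | C#C/C=C/C[C@@H](Cl)[C@H](C[C@H]1O[C@@H](CC)[C@H](Br)C[C@H]1Cl)OC(C)=O | target

**Step count**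
Total: 25 steps. Longest linear sequence: 23 steps (steps 1–8, then 11–25, from 1); the furan branch (steps 9 and 10) joins at step 11.

**Steps most likely to fail**

Step 22. Substitution at C10 has to proceed along the axial trajectory next to the branched C9 and the ring oxygen. It may therefore be slow, and elimination toward C11 or simple return of the alcohol could take over at the temperature the phosphonium route needs. The fallback sets out from 27 and separates activation from substitution. The C10 hydroxyl is converted with ClCH2SO2Cl and 2,6-lutidine (CH2Cl2, 0 °C) into the chloromethanesulfonate F1, an isolable and compact leaving group. F1 is then displaced by LiCl in DMF at room temperature with inversion, which returns to the route at 28.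

Step 20. The axial alkoxyphosphonium ion at C12 has anti-periplanar axial hydrogens on C11 and C13, so E2 elimination may compete with equatorial attack of bromide at 70 °C. The fallback sets out from 25. The C12 hydroxyl is turned into the trifluoromethanesulfonate F2 (Tf2O, 2,6-lutidine, CH2Cl2, −78 °C), which is displaced without isolation of by-products by n-Bu4NBr at −20 °C. At this temperature substitution should outrun elimination, and the sequence returns to the route at 26.

Step 16. Facial selectivity of hydroperoxide addition at C10 may be poor, because the neighbouring C8 substituent is only pseudo-equatorial, and base may isomerise the enone. The fallback sets out from 21 and lets a hydroxyl group steer the oxygen. Reduction with NaBH4 and CeCl3·7H2O (MeOH, −78 °C) should give the allylic alcohol F3 with the C12 hydroxyl trans to ethyl. Hydroxyl-directed epoxidation with VO(acac)2 and t-BuOOH then places the epoxide oxygen on the hydroxyl face, which is the face opposite to C8, to give the syn epoxy alcohol F4. Oxidation with Dess–Martin periodinane returns to the route at 22.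

**Further compounds**
F1 | step 22 | (2R,3S,5R,6S)-5-bromo-2-[(2S,3R,5E)-2-(tert-butyldimethylsilyloxy)-3-chloro-8-(triisopropylsilyl)oct-5-en-7-yn-1-yl]-6-ethyltetrahydro-2H-pyran-3-yl chloromethanesulfonate | CC[C@@H]1O[C@H](C[C@H](O[Si](C)(C)C(C)(C)C)[C@H](Cl)C/C=C/C#C[Si](C(C)C)(C(C)C)C(C)C)[C@@H](OS(=O)(=O)CCl)C[C@H]1Br
F2 | step 20 | (2S,3S,5S,6R)-6-[(2S,3R,5E)-2-(tert-butyldimethylsilyloxy)-3-chloro-8-(triisopropylsilyl)oct-5-en-7-yn-1-yl]-2-ethyl-5-(triethylsilyloxy)tetrahydro-2H-pyran-3-yl trifluoromethanesulfonate | CC[C@@H]1O[C@H](C[C@H](O[Si](C)(C)C(C)(C)C)[C@H](Cl)C/C=C/C#C[Si](C(C)C)(C(C)C)C(C)C)[C@@H](O[Si](CC)(CC)CC)C[C@@H]1OS(=O)(=O)C(F)(F)F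
F3 | step 16 | (2S,3R,6R)-6-[(2S,3R,5E)-2-(tert-butyldimethylsilyloxy)-3-chloro-8-(triisopropylsilyl)oct-5-en-7-yn-1-yl]-2-ethyl-3,6-dihydro-2H-pyran-3-ol | CC[C@@H]1O[C@H](C[C@H](O[Si](C)(C)C(C)(C)C)[C@H](Cl)C/C=C/C#C[Si](C(C)C)(C(C)C)C(C)C)C=C[C@H]1O
F4 | step 16 | (1R,2R,4S,5S,6S)-2-[(2S,3R,5E)-2-(tert-butyldimethylsilyloxy)-3-chloro-8-(triisopropylsilyl)oct-5-en-7-yn-1-yl]-4-ethyl-3,7-dioxabicyclo[4.1.0]heptan-5-ol (epoxide oxygen and hydroxyl both trans to ethyl and to the side chain) | CC[C@@H]1O[C@H](C[C@H](O[Si](C)(C)C(C)(C)C)[C@H](Cl)C/C=C/C#C[Si](C(C)C)(C(C)C)C(C)C)[C@H]2O[C@H]2[C@H]1O
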